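**Retrosynthetic overview**
1. Target 20 ⇐ benzyl ester diacetate 19 (hydrogenolysis) ⇐ (3S)-3,4-dihydroisochromen-1-one 16 (lactone opening, acetylation) ⇐ isochromen-1-one 15 (asymmetric hydrogenation sets C-2′).
2. Key disconnection of 15: the bond from ring carbon C-6 to side-chain carbon C-1′, the bond from C-1 to the carboxyl carbon and the O–C-2′ bond, all in one step, leading back to aryne 13, terminal alkyne 12 and CO2.
3. Enabling feature: benzene ring A carries the carboxyl (C-1) and the side chain (C-6) on adjacent carbons with an oxygen at C-2 beside this pair, and the C-2′ oxygen is δ to the carboxyl carbon. The adjacent pair is the footprint of an aryne triple bond, the C-2 oxygen steers the carbon nucleophile to C-6 and CO2 to C-1, and one oxygen of CO2 becomes the C-2′ oxygen through pyranone ring B.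
4. Ring order: ring A is bought; ring B (the lactone) is closed in the key step and opened again in step 9.
5. Fragments: alkyne 12 from (S)-2-methyloxirane and dec-1-yne (epoxide opening, alkyne zipper, acetylation); aryne precursor 6 from 3,5-bis(benzyloxy)phenol (bromination, silylation, retro-Brook rearrangement and triflation).

Key step: step 7

Remark: C-1 to C-6 are the ring carbons of the target (C-1 carboxyl-bearing, C-6 chain-bearing) and C-1′ to C-13′ the side-chain carbons; compounds 1, 7 and 8 are taken to be purchasable.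

**Route**

Step 1
Reactants: 1 3,5-bis(benzyloxy)phenol
Product: 2 2-bromo-3,5-bis(benzyloxy)phenol
Conditions: NBS (1.0 equiv), iPr2NH (cat.), CH2Cl2, −78 → 0 °C
Reagents that add atoms: N-bromosuccinimide, O=C1CCC(=O)N1Br
Why: Electrophilic aromatic bromination of a phenol with amine-mediated ortho delivery should place bromine at the position flanked by hydroxyl and benzyloxy (the two ortho positions are equivalent by symmetry), while C-4 between the two benzyloxy groups is shielded and one equivalent at low temperature limits dibromination.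

Step 2
Reactants: 2 2-bromo-3,5-bis(benzyloxy)phenol
Product: 3 [3,5-bis(benzyloxy)-2-bromophenoxy]trimethylsilane
Conditions: HMDS, THF, 65 °C; evaporation
Reagents that add atoms: hexamethyldisilazane, C[Si](C)(C)N[Si](C)(C)C
Why: O-Silylation of a phenol with hexamethyldisilazane should give the aryl silyl ether needed for the silyl shift, with ammonia as the only by-product.

Step 3
Reactants: 3 [3,5-bis(benzyloxy)-2-bromophenoxy]trimethylsilane
Product: 6 3,5-bis(benzyloxy)-2-(trimethylsilyl)phenyl trifluoromethanesulfonate, via aryllithium 4 (not isolated), via lithium 2-silylphenolate 5 (not isolated)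
Conditions: n-BuLi, THF, −100 → −78 °C; then Tf2O, −100 → −78 °C
Reagents that add atoms: trifluoromethanesulfonic anhydride, O=S(=O)(OS(=O)(=O)C(F)(F)F)C(F)(F)F
Why: Bromine–lithium exchange followed by a 1,3 oxygen-to-carbon silyl shift (retro-Brook rearrangement) should give a phenolate that is O-triflated, the standard entry to 2-(trimethylsilyl)aryl triflates, and the benzyl ethers should survive the short exposure to n-BuLi at low temperature.

Step 4
Reactants: 7 dec-1-yne; 8 (S)-2-methyloxirane
Product: 10 (2S)-tridec-4-yn-2-ol, via lithium dec-1-yn-1-ide 9 (not isolated)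
Conditions: n-BuLi, THF, −78 °C; BF3·OEt2; then 8, −78 °C
Reagents that add atoms: none
Why: BF3-promoted opening of the epoxide by the lithium acetylide (Yamaguchi–Hirao alkynylation) should occur at the unsubstituted carbon, so the stereocentre of 8 is carried over unchanged as (S).

Step 5
Reactants: 10 (2S)-tridec-4-yn-2-ol
Product: 11 (2S)-tridec-12-yn-2-ol
Conditions: KH, H2N(CH2)3NH2, 0 °C → rt; then H2O
Reagents that add atoms: none
Why: In the alkyne zipper reaction potassium 3-aminopropylamide should move the triple bond by successive propargyl–allenyl proton shifts to the chain end, where the acetylide forms irreversibly, while the carbinol carbon is held as an alkoxide, cannot be passed and keeps its configuration.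

Step 6
Reactants: 11 (2S)-tridec-12-yn-2-ol
Product: 12 (2S)-tridec-12-yn-2-yl acetate
Conditions: Ac2O, pyridine, DMAP (cat.), CH2Cl2, 0 °C → rt
Reagents that add atoms: acetic anhydride, CC(=O)OC(C)=O
Why: DMAP-catalysed acylation at oxygen should mask the hydroxyl, which would otherwise add to the aryne, without touching the stereocentre, and the ester is removed together with the lactone opening in step 9.

Step 7
Reactants: 6 3,5-bis(benzyloxy)-2-(trimethylsilyl)phenyl trifluoromethanesulfonate; 12 (2S)-tridec-12-yn-2-yl acetate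
Product: 15 (2S)-11-[6,8-bis(benzyloxy)-1-oxo-1H-isochromen-3-yl]undecan-2-yl acetate, via 3,5-bis(benzyloxy)benzyne 13 (not isolated), via cesium 2-alkynylbenzoate 14 (not isolated)
Conditions: (IPr)CuCl (10 mol %; IPr = 1,3-bis(2,6-diisopropylphenyl)imidazol-2-ylidene, monovalent copper), CsF, Cs2CO3, CO2 (1 atm), MeCN, 80 °C
Reagents that add atoms: carbon dioxide, O=C=O
Why: Fluoride removes the silyl group of 6 and triflate leaves to give aryne 13; the alkynylcopper generated from 12, Cs2CO3 and (IPr)CuCl adds across the strained triple bond, the arylcopper inserts CO2, and carboxylate 14 attacks the copper-activated alkyne, protonation of the vinylcopper at C-4 releasing 15 and the catalyst. The closest known reaction type is the NHC–copper-catalysed three-component coupling of 2-silylaryl triflates, terminal alkynes and CO2 to 3-substituted isocoumarins. Ring B closes in the 6-endo-dig mode by attack of a carboxylate oxygen on the chain-bearing alkyne carbon, so one oxygen of CO2 becomes the C-2′ oxygen of the target. No stereocentre is formed. The step needs regioselection on the aryne, and the benzyloxy group on the carbon next to the triple bond secures it: its inductive pull distorts the aryne so that the remote aryne carbon is the more electrophilic one and the new carbon–copper bond sits beside oxygen, so the alkynyl carbon (future C-1′) bonds to C-6 and CO2 to C-1. It also needs carboxylation to outrun protonation of the arylcopper, which a dry CO2-saturated medium favours, and 6-endo over 5-exo closure, which the alkyl-substituted alkyne under copper activation favours.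

Step 8
Reactants: 15 (2S)-11-[6,8-bis(benzyloxy)-1-oxo-1H-isochromen-3-yl]undecan-2-yl acetate
Product: 16 (2S)-11-[(3S)-6,8-bis(benzyloxy)-1-oxo-3,4-dihydro-1H-isochromen-3-yl]undecan-2-yl acetate
Conditions: Ru(2-methylallyl)2(cod) (5 mol %), SINpEt·HBF4 (single enantiomer of 1,3-bis[1-(1-naphthyl)ethyl]imidazolinium tetrafluoroborate), KOtBu, then chiral 1,2-diphenylethane-1,2-diamine (antipodes chosen for 3S), H2 (50 bar), NaOtBu (cat.), n-hexane/toluene, 25 °C
Reagents that add atoms: none
Why: Enantioselective hydrogenation of the C-3/C-4 enol-lactone double bond of 3-substituted isocoumarins by chiral ruthenium NHC–diamine catalysts is a known catalyst-controlled reaction, so the catalyst antipode should select the face and set C-3 (C-2′ of the target) as (S), while the benzyl ethers and the arene are untouched and any loss of the remote acetate is harmless because step 9 removes it.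

Step 9
Reactants: 16 (2S)-11-[(3S)-6,8-bis(benzyloxy)-1-oxo-3,4-dihydro-1H-isochromen-3-yl]undecan-2-yl acetate
Product: 19 benzyl 2,4-bis(benzyloxy)-6-[(2S,12S)-2,12-diacetoxytridecyl]benzoate, via potassium dihydroxy carboxylate 17 (not isolated), via benzyl dihydroxy ester 18 (not isolated)
Conditions: KOH, THF/MeOH/H2O, 50 °C; CO2, then evaporation to dryness; BnBr, DMF, rt; Ac2O, pyridine, DMAP (cat.), 0 °C → rt
Reagents that add atoms: potassium hydroxide, [K+].[OH-]; benzyl bromide, BrCc1ccccc1; acetic anhydride, CC(=O)OC(C)=O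
Why: Saponification should open the lactone by acyl–oxygen cleavage (the C-2′–O bond and its configuration are retained) and remove the acetate, SN2 O-alkylation of the carboxylate esterifies without activating the acyl carbon, and immediate DMAP-catalysed acetylation caps both secondary hydroxyls before the hydroxy ester can close again, the doubly ortho-substituted benzoate being slow to suffer attack.

Step 10
Reactants: 19 benzyl 2,4-bis(benzyloxy)-6-[(2S,12S)-2,12-diacetoxytridecyl]benzoate
Product: 20 2-[(2S,12S)-2,12-diacetoxytridecyl]-4,6-dihydroxybenzoic acid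
Conditions: H2 (1 atm), Pd/C, EtOAc, rt
Reagents that add atoms: none
Why: Hydrogenolysis of the benzyl ester and of both aryl benzyl ethers over palladium on carbon under neutral conditions should leave the two acetates, both stereocentres and the arene untouched and free the acid without heat, which avoids decarboxylation.

**Compound list**
1 | 3,5-bis(benzyloxy)phenol | Oc1cc(OCc2ccccc2)cc(OCc2ccccc2)c1 | starting material
2 | 2-bromo-3,5-bis(benzyloxy)phenol | Oc1cc(OCc2ccccc2)cc(OCc2ccccc2)c1Br | intermediate
3 | [3,5-bis(benzyloxy)-2-bromophenoxy]trimethylsilane | C[Si](C)(C)Oc1cc(OCc2ccccc2)cc(OCc2ccccc2)c1Br | intermediate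
4 | [3,5-bis(benzyloxy)-2-lithiophenoxy]trimethylsilane (aryllithium) | C[Si](C)(C)Oc1cc(OCc2ccccc2)cc(OCc2ccccc2)c1[Li] | intermediate
5 | lithium 3,5-bis(benzyloxy)-2-(trimethylsilyl)phenolate | C[Si](C)(C)c1c([O-])cc(OCc2ccccc2)cc1OCc1ccccc1.[Li+] | intermediate
6 | 3,5-bis(benzyloxy)-2-(trimethylsilyl)phenyl trifluoromethanesulfonate | C[Si](C)(C)c1c(OS(=O)(=O)C(F)(F)F)cc(OCc2ccccc2)cc1OCc1ccccc1 | intermediate
7 | dec-1-yne | C#CCCCCCCCC | starting material
8 | (S)-2-methyloxirane | C[C@H]1CO1 | starting material
9 | lithium dec-1-yn-1-ide | [Li+].[C-]#CCCCCCCCC | intermediate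
10 | (2S)-tridec-4-yn-2-ol | C[C@H](O)CC#CCCCCCCCC | intermediate
11 | (2S)-tridec-12-yn-2-ol | C[C@H](O)CCCCCCCCCC#C | intermediate
12 | (2S)-tridec-12-yn-2-yl acetate | C[C@H](OC(C)=O)CCCCCCCCCC#C | intermediate
13 | 3,5-bis(benzyloxy)benzyne | C1#CC(OCc2ccccc2)=CC(OCc2ccccc2)=C1 | intermediate
14 | cesium 2-[(12S)-12-acetoxytridec-1-yn-1-yl]-4,6-bis(benzyloxy)benzoate | [Cs+].[O-]C(=O)c1c(OCc2ccccc2)cc(OCc2ccccc2)cc1C#CCCCCCCCCC[C@H](C)OC(C)=O | intermediate
15 | (2S)-11-[6,8-bis(benzyloxy)-1-oxo-1H-isochromen-3-yl]undecan-2-yl acetate | CC(=O)O[C@@H](C)CCCCCCCCCC1=Cc2cc(OCc3ccccc3)cc(OCc3ccccc3)c2C(=O)O1 | intermediate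
16 | (2S)-11-[(3S)-6,8-bis(benzyloxy)-1-oxo-3,4-dihydro-1H-isochromen-3-yl]undecan-2-yl acetate | O=C1O[C@@H](CCCCCCCCC[C@H](C)OC(C)=O)Cc2cc(OCc3ccccc3)cc(OCc3ccccc3)c21 | intermediate
17 | potassium 2,4-bis(benzyloxy)-6-[(2S,12S)-2,12-dihydroxytridecyl]benzoate | [K+].[O-]C(=O)c1c(OCc2ccccc2)cc(OCc2ccccc2)cc1C[C@@H](O)CCCCCCCCC[C@H](C)O | intermediate
18 | benzyl 2,4-bis(benzyloxy)-6-[(2S,12S)-2,12-dihydroxytridecyl]benzoate | O=C(OCc1ccccc1)c1c(OCc2ccccc2)cc(OCc2ccccc2)cc1C[C@@H](O)CCCCCCCCC[C@H](C)O | intermediate
19 | benzyl 2,4-bis(benzyloxy)-6-[(2S,12S)-2,12-diacetoxytridecyl]benzoate | O=C(OCc1ccccc1)c1c(OCc2ccccc2)cc(OCc2ccccc2)cc1C[C@@H](OC(C)=O)CCCCCCCCC[C@H](C)OC(C)=O | intermediate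
20 | 2-[(2S,12S)-2,12-diacetoxytridecyl]-4,6-dihydroxybenzoic acid | CC(=O)O[C@@H](CCCCCCCCC[C@H](C)OC(C)=O)Cc1cc(O)cc(O)c1C(=O)O | target

**Step count**
Total: 10 steps. Longest linear sequence: 7 steps (steps 4, 5, 6, 7, 8, 9, 10; the arene branch through steps 1, 2, 3 is equally long).

**Steps most likely to fail**

Step 7. The arylcopper may be protonated before it takes up CO2, the alkynylcopper may add to the wrong aryne carbon, or the carboxylate may close 5-exo instead of 6-endo. The fallback makes the same aryl–alkyne bond by Sonogashira coupling; it sets out from alkyne 12 and comes back at 15. Methyl 2,4,6-trihydroxybenzoate F1 (purchased) would be benzylated twice (BnBr, K2CO3, acetone; the hydrogen-bonded ortho hydroxyl stays free) to methyl 2,4-bis(benzyloxy)-6-hydroxybenzoate F2 and triflated (Tf2O, pyridine, CH2Cl2) to methyl 2,4-bis(benzyloxy)-6-(trifluoromethylsulfonyloxy)benzoate F3. Coupling of F3 with 12 (PdCl2(PPh3)2, CuI, Et3N, DMF, 70 °C) should give methyl 2-[(12S)-12-acetoxytridec-1-yn-1-yl]-4,6-bis(benzyloxy)benzoate F4. Acid-promoted 6-endo-dig lactonisation with loss of the ester methyl (Cu(OTf)2 cat., CF3CO2H, 1,2-dichloroethane, 60 °C) should then return 15.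

Step 8. Face selection by the catalyst may be insufficient, or the hydrogenation of the hindered, long-chain enol lactone may stall. The fallback sets C-2′ by ketone reduction instead; it sets out from 15 and comes back at 18. KOH (THF/MeOH/H2O) should open the enol lactone and cleave the acetate to potassium 2,4-bis(benzyloxy)-6-[(12S)-12-hydroxy-2-oxotridecyl]benzoate F5, which BnBr in DMF converts to benzyl 2,4-bis(benzyloxy)-6-[(12S)-12-hydroxy-2-oxotridecyl]benzoate F6. Reduction of the 1-aryl-2-alkanone carbonyl with an (S)-selective ketoreductase from a screening panel (NADP+, isopropanol, buffer/DMSO, 30 °C) should give 18, which is acetylated as in the last operation of step 9 to 19.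

Step 9. The hydroxy ester may close back to the lactone before both hydroxyls are acetylated. The fallback never has a free C-2′ hydroxyl beside an acyl group; it sets out from 16 and comes back at 20.
- LiAlH4 (THF, 0 °C) should reduce lactone and acetate to (2S,12S)-1-[3,5-bis(benzyloxy)-2-(hydroxymethyl)phenyl]tridecane-2,12-diol F7.
- TBSCl and imidazole (CH2Cl2, 0 °C) should silylate the primary benzylic hydroxyl to the silyl ether F8, although this hydroxyl is flanked by two ortho substituents and the selectivity over the secondary hydroxyls would need checking.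
- Ac2O, pyridine and DMAP should give the diacetate F9, and TBAF buffered with AcOH the benzylic alcohol F10.
- Dess–Martin periodinane should give the aldehyde F11, and Pinnick oxidation (NaClO2, NaH2PO4, 2-methyl-2-butene, t-BuOH/H2O) 2,4-bis(benzyloxy)-6-[(2S,12S)-2,12-diacetoxytridecyl]benzoic acid F12.
- Hydrogenolysis (H2, Pd/C, EtOAc) should then give 20.

**Further compounds**
F1 | step 7 | methyl 2,4,6-trihydroxybenzoate | COC(=O)c1c(O)cc(O)cc1O
F2 | step 7 | methyl 2,4-bis(benzyloxy)-6-hydroxybenzoate | COC(=O)c1c(O)cc(OCc2ccccc2)cc1OCc1ccccc1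
F3 | step 7 | methyl 2,4-bis(benzyloxy)-6-(trifluoromethylsulfonyloxy)benzoate | COC(=O)c1c(OS(=O)(=O)C(F)(F)F)cc(OCc2ccccc2)cc1OCc1ccccc1
F4 | step 7 | methyl 2-[(12S)-12-acetoxytridec-1-yn-1-yl]-4,6-bis(benzyloxy)benzoate | COC(=O)c1c(OCc2ccccc2)cc(OCc2ccccc2)cc1C#CCCCCCCCCC[C@H](C)OC(C)=O
F5 | step 8 | potassium 2,4-bis(benzyloxy)-6-[(12S)-12-hydroxy-2-oxotridecyl]benzoate | [K+].[O-]C(=O)c1c(OCc2ccccc2)cc(OCc2ccccc2)cc1CC(=O)CCCCCCCCC[C@H](C)O
F6 | step 8 | benzyl 2,4-bis(benzyloxy)-6-[(12S)-12-hydroxy-2-oxotridecyl]benzoate | O=C(OCc1ccccc1)c1c(OCc2ccccc2)cc(OCc2ccccc2)cc1CC(=O)CCCCCCCCC[C@H](C)O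
F7 | step 9 | (2S,12S)-1-[3,5-bis(benzyloxy)-2-(hydroxymethyl)phenyl]tridecane-2,12-diol | OCc1c(OCc2ccccc2)cc(OCc2ccccc2)cc1C[C@@H](O)CCCCCCCCC[C@H](C)O
F8 | step 9 | (2S,12S)-1-[3,5-bis(benzyloxy)-2-(tert-butyldimethylsilyloxymethyl)phenyl]tridecane-2,12-diol | CC(C)(C)[Si](C)(C)OCc1c(OCc2ccccc2)cc(OCc2ccccc2)cc1C[C@@H](O)CCCCCCCCC[C@H](C)O
F9 | step 9 | (2S,12S)-1-[3,5-bis(benzyloxy)-2-(tert-butyldimethylsilyloxymethyl)phenyl]tridecane-2,12-diyl diacetate | CC(C)(C)[Si](C)(C)OCc1c(OCc2ccccc2)cc(OCc2ccccc2)cc1C[C@@H](OC(C)=O)CCCCCCCCC[C@H](C)OC(C)=O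
F10 | step 9 | (2S,12S)-1-[3,5-bis(benzyloxy)-2-(hydroxymethyl)phenyl]tridecane-2,12-diyl diacetate | OCc1c(OCc2ccccc2)cc(OCc2ccccc2)cc1C[C@@H](OC(C)=O)CCCCCCCCC[C@H](C)OC(C)=O
F11 | step 9 | (2S,12S)-1-[3,5-bis(benzyloxy)-2-formylphenyl]tridecane-2,12-diyl diacetate | O=Cc1c(OCc2ccccc2)cc(OCc2ccccc2)cc1C[C@@H](OC(C)=O)CCCCCCCCC[C@H](C)OC(C)=O
F12 | step 9 | 2,4-bis(benzyloxy)-6-[(2S,12S)-2,12-diacetoxytridecyl]benzoic acid | OC(=O)c1c(OCc2ccccc2)cc(OCc2ccccc2)cc1C[C@@H](OC(C)=O)CCCCCCCCC[C@H](C)OC(C)=O
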